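**Retrosynthetic overview**
- The target comes from its 5‑O‑MOM ether, formed by dehydrogenative 2'‑O→C2 furan closure of a 2',4',5'‑trihydroxy‑3'‑prenylisoflavone (the presumed biogenetic precursor) through its own ring‑B quinone.
- That isoflavone comes from a one‑flask union of a ring‑A o‑hydroxyaryl enaminone with 2‑hydroxy‑3‑prenyl‑1,4‑benzoquinone: conjugate addition makes C3–C1', then the only free ring‑A phenol closes ring C on C2 with loss of Me2NH.
- The enaminone comes from 6‑acetyl‑5‑hydroxy‑7‑MOMO‑2,2,8‑trimethylchromene, made by prenal annulation (o‑quinone methide, oxa‑6π) on 3‑methylphloroacetophenone whose three phenols are told apart by Bn / MOM / hydrogenolysis.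
- The hydroxyquinone comes from Teuber oxidation of 2‑prenylresorcinol, made by ortho‑lithiation/prenylation of resorcinol bis‑MOM ether.
- Ring order: dimethylpyran first, then pyranone ring C, then the furan (the last two in one flask); rings A and B are bought.

Assumption: the target SMILES has no stereocentre and no stereogenic double bond, so it is achiral and no step needs stereocontrol; small reagents that deliver atoms are given by name and SMILES in each step and are not numbered.

**Step 1**
Reactants: 1 1-(2,4,6-trihydroxy-3-methylphenyl)ethan-1-one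
Product: 2 1-[4,6-bis(benzyloxy)-2-hydroxy-3-methylphenyl]ethan-1-one
Conditions: BnBr (2.05 equiv), K2CO3 (2.2 equiv), acetone, reflux
Reagents that add atoms: benzyl bromide, BrCc1ccccc1
Why: Williamson ether synthesis in which the non-chelated 4-OH and then the 6-OH (flanked only by H) react, while the 2-OH, buttressed between acetyl and methyl and locked in its hydrogen bond to the ketone, stays free (the usual selectivity of 3-alkylphloroacetophenones).

**Step 2**
Reactants: 2 1-[4,6-bis(benzyloxy)-2-hydroxy-3-methylphenyl]ethan-1-one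
Product: 3 1-[4,6-bis(benzyloxy)-2-(methoxymethoxy)-3-methylphenyl]ethan-1-one
Conditions: NaH (1.2 equiv), MOMCl (1.3 equiv), DMF, 0 → 25 °C
Reagents that add atoms: chloromethyl methyl ether, COCCl
Why: Williamson-type O-alkylation (MOM acetal formation) of the sodium phenoxide caps the oxygen destined to be the chelated 5-OH, so that only the 6-oxygen can later close the pyranone ring.

**Step 3**
Reactants: 3 1-[4,6-bis(benzyloxy)-2-(methoxymethoxy)-3-methylphenyl]ethan-1-one
Product: 4 1-[4,6-dihydroxy-2-(methoxymethoxy)-3-methylphenyl]ethan-1-one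
Conditions: H2 (1 atm), 10% Pd/C, EtOAc/MeOH, 25 °C
Reagents that add atoms: none
Why: Catalytic hydrogenolysis removes both benzyl ethers while the MOM acetal and the aryl ketone survive, and it is run before any C=C bond is present.

**Step 4**
Reactants: 4 1-[4,6-dihydroxy-2-(methoxymethoxy)-3-methylphenyl]ethan-1-one
Product: 6 1-[5-hydroxy-7-(methoxymethoxy)-2,2,8-trimethyl-2H-chromen-6-yl]ethan-1-one, via ortho-quinone methide 5 (not isolated)
Conditions: 3-methylbut-2-enal (1.5 equiv), ethylenediammonium diacetate (20 mol %), toluene, 110 °C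
Reagents that add atoms: 3-methylbut-2-enal, CC(C)=CC=O
Why: Knoevenagel-type condensation at C5 (the only free ring carbon) gives ortho-quinone methide 5, whose oxa-6π electrocyclisation onto the non-chelated 4-oxygen forms the 2,2-dimethylpyran (formal [3+3] chromene annulation, the same quinone methide closure thought to turn prenylphenols into dimethylpyrans in the plant), while the 6-OH stays hydrogen-bonded to the acetyl group.

**Step 5**
Reactants: 6 1-[5-hydroxy-7-(methoxymethoxy)-2,2,8-trimethyl-2H-chromen-6-yl]ethan-1-one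
Product: 7 (E)-3-(dimethylamino)-1-[5-hydroxy-7-(methoxymethoxy)-2,2,8-trimethyl-2H-chromen-6-yl]prop-2-en-1-one
Conditions: Me2NCH(OMe)2 (2 equiv), toluene, 90 °C
Reagents that add atoms: N,N-dimethylformamide dimethyl acetal, COC(OC)N(C)C
Why: Enaminone formation by condensation of the methyl ketone with the amide acetal gives the push-pull E-enaminone, whose aminomethylene carbon is the future C2 and whose α-carbon is the nucleophile of step 10; the only phenol is chelated and is not methylated.

**Step 6**
Reactants: 8 benzene-1,3-diol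
Product: 9 1,3-bis(methoxymethoxy)benzene
Conditions: NaH (2.4 equiv), MOMCl (2.4 equiv), DMF, 0 → 25 °C
Reagents that add atoms: chloromethyl methyl ether, COCCl
Why: Williamson-type double MOM protection installs the two acetal directing groups needed for the ortho-lithiation.

**Step 7**
Reactants: 9 1,3-bis(methoxymethoxy)benzene
Product: 11 1,3-bis(methoxymethoxy)-2-(3-methylbut-2-en-1-yl)benzene, via aryllithium 10 (not isolated)
Conditions: n-BuLi, TMEDA, THF, 0 → 25 °C; then 1-bromo-3-methylbut-2-ene, −78 → 25 °C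
Reagents that add atoms: 1-bromo-3-methylbut-2-ene, CC(C)=CCBr; n-butyllithium, [Li]CCCC (lithium of 10 only)
Why: Directed ortho-metalation, in which both OMOM groups steer n-BuLi to C2 to give aryllithium 10, followed by SN2 alkylation with prenyl bromide, places the prenyl group between the two oxygens with full regiocontrol.

**Step 8**
Reactants: 11 1,3-bis(methoxymethoxy)-2-(3-methylbut-2-en-1-yl)benzene
Product: 12 2-(3-methylbut-2-en-1-yl)benzene-1,3-diol
Conditions: HCl (2 M in MeOH), 25 °C
Reagents that add atoms: none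
Why: Acid-catalysed acetal cleavage (transacetalisation to dimethoxymethane) frees both phenols at room temperature, mild enough to avoid cyclisation of the ortho-prenylphenol to a chroman.

**Step 9**
Reactants: 12 2-(3-methylbut-2-en-1-yl)benzene-1,3-diol
Product: 13 2-hydroxy-3-(3-methylbut-2-en-1-yl)cyclohexa-2,5-diene-1,4-dione
Conditions: potassium nitrosodisulfonate K2[ON(SO3)2] (2.5 equiv), KH2PO4 buffer, H2O/acetone, 0 → 20 °C
Reagents that add atoms: potassium nitrosodisulfonate, [K+].[K+].[O]N(S(=O)(=O)[O-])S(=O)(=O)[O-]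
Why: Teuber oxidation, in which the phenoxyl radical is trapped para by a second nitroxide and collapses to the para-quinone, leaves the second OH in place as a 2-hydroxy-1,4-benzoquinone, and the prenyl alkene does not react with this radical oxidant.

**Step 10**
Reactants: 7 (E)-3-(dimethylamino)-1-[5-hydroxy-7-(methoxymethoxy)-2,2,8-trimethyl-2H-chromen-6-yl]prop-2-en-1-one; 13 2-hydroxy-3-(3-methylbut-2-en-1-yl)cyclohexa-2,5-diene-1,4-dione
Product: 17 triquetrumone A, via trihydroxyisoflavone 14 (not isolated), via isoflavone quinone 15 (not isolated), via 5-O-MOM-triquetrumone A 16 (not isolated)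
Conditions: 13 (2.2 equiv), AcOH (5 equiv), MeCN, argon, 25 → 45 °C; then 2 M HCl in MeOH, 40 °C
Reagents that add atoms: none
Why: Proposed new method: the enaminone α-carbon adds in a Michael sense to C5 of the 2-hydroxyquinone (the position enamines take in Nenitzescu reactions of 2-alkoxyquinones), the adduct re-aromatises and the only free ring-A phenol closes onto the aminomethylene carbon with loss of Me2NH to give 14 (electrophile-triggered chromone annulation of o-hydroxyaryl enaminones), a second equivalent of 13 oxidises the hydroxyquinol ring to quinone 15, whose 2'-oxygen adds to C2 and tautomerises to the aromatic benzofuran-catechol 16 (the dehydrogenative 2'-O to C2 closure assumed in coumaronochromone biosynthesis and known from DDQ cyclisations of 2'-hydroxyisoflavones), and methanolic HCl then cleaves the chelated 5-O-MOM group; closest known reaction types are the Nenitzescu benzofuran and 5-hydroxyindole syntheses.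

**Compound list**
1 | 1-(2,4,6-trihydroxy-3-methylphenyl)ethan-1-one (3-methylphloroacetophenone) | CC(=O)c1c(O)cc(O)c(C)c1O | starting material
2 | 1-[4,6-bis(benzyloxy)-2-hydroxy-3-methylphenyl]ethan-1-one | CC(=O)c1c(O)c(C)c(OCc2ccccc2)cc1OCc1ccccc1 | intermediate
3 | 1-[4,6-bis(benzyloxy)-2-(methoxymethoxy)-3-methylphenyl]ethan-1-one | CC(=O)c1c(OCOC)c(C)c(OCc2ccccc2)cc1OCc1ccccc1 | intermediate
4 | 1-[4,6-dihydroxy-2-(methoxymethoxy)-3-methylphenyl]ethan-1-one | CC(=O)c1c(OCOC)c(C)c(O)cc1O | intermediate
5 | 4-acetyl-5-hydroxy-3-(methoxymethoxy)-2-methyl-6-(3-methylbut-2-en-1-ylidene)cyclohexa-2,4-dien-1-one (ortho-quinone methide) | CC(=O)C1=C(O)C(=CC=C(C)C)C(=O)C(C)=C1OCOC | intermediate (not isolated)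
6 | 1-[5-hydroxy-7-(methoxymethoxy)-2,2,8-trimethyl-2H-chromen-6-yl]ethan-1-one | CC(=O)c1c(O)c2C=CC(C)(C)Oc2c(C)c1OCOC | intermediate
7 | (E)-3-(dimethylamino)-1-[5-hydroxy-7-(methoxymethoxy)-2,2,8-trimethyl-2H-chromen-6-yl]prop-2-en-1-one | CN(C)/C=C/C(=O)c1c(O)c2C=CC(C)(C)Oc2c(C)c1OCOC | intermediate
8 | benzene-1,3-diol (resorcinol) | Oc1cccc(O)c1 | starting material
9 | 1,3-bis(methoxymethoxy)benzene | COCOc1cccc(OCOC)c1 | intermediate
10 | [2,6-bis(methoxymethoxy)phenyl]lithium | [Li]c1c(OCOC)cccc1OCOC | intermediate (not isolated)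
11 | 1,3-bis(methoxymethoxy)-2-(3-methylbut-2-en-1-yl)benzene | COCOc1cccc(OCOC)c1CC=C(C)C | intermediate
12 | 2-(3-methylbut-2-en-1-yl)benzene-1,3-diol (2-prenylresorcinol) | CC(C)=CCc1c(O)cccc1O | intermediate
13 | 2-hydroxy-3-(3-methylbut-2-en-1-yl)cyclohexa-2,5-diene-1,4-dione | CC(C)=CCC1=C(O)C(=O)C=CC1=O | intermediate
14 | 5-(methoxymethoxy)-6,8,8-trimethyl-3-[2,4,5-trihydroxy-3-(3-methylbut-2-en-1-yl)phenyl]-4H,8H-pyrano[2,3-f]chromen-4-one | CC(C)=CCc1c(O)c(O)cc(c1O)-c1coc2c3C=CC(C)(C)Oc3c(C)c(OCOC)c2c1=O | intermediate (not isolated)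
15 | 2-hydroxy-5-[5-(methoxymethoxy)-6,8,8-trimethyl-4-oxo-4H,8H-pyrano[2,3-f]chromen-3-yl]-3-(3-methylbut-2-en-1-yl)cyclohexa-2,5-diene-1,4-dione | CC(C)=CCC1=C(O)C(=O)C=C(C1=O)c1coc2c3C=CC(C)(C)Oc3c(C)c(OCOC)c2c1=O | intermediate (not isolated)
16 | 5-O-(methoxymethyl)triquetrumone A (target with OCH2OCH3 in place of the chelated 5-OH) | CC(C)=CCc1c(O)c(O)cc2c1oc1oc3c4c(c(C)c(OCOC)c3c(=O)c12)OC(C)(C)C=C4 | intermediate (not isolated)
17 | triquetrumone A | CC(C)=CCc1c(O)c(O)cc2c1oc1oc3c4c(c(C)c(O)c3c(=O)c12)OC(C)(C)C=C4 | target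

**Step count and risks**
Total steps: 10. Longest linear sequence: 6 (steps 1, 2, 3, 4, 5 and 10, from compound 1).

Step 10 is the least secure step: the enaminone may simply cyclise to the 3-unsubstituted chromone, or add to the other quinone position. The fallback sets out from 7 and 11 and comes back at 17. I2 in CHCl3 at 25 °C turns 7 into 3-iodochromone F1 (iodocyclisation with loss of dimethylamine). Compound 11 is lithiated at a ring position next to OMOM (n-BuLi, TMEDA, THF, 0 °C) and quenched with B(OMe)3 to give, after aqueous work-up, arylboronic acid F2. Suzuki coupling of F1 and F2 (Pd(PPh3)4, K2CO3, DME/H2O, 80 °C) gives tris-MOM isoflavone F3, and 2 M HCl in MeOH gives trihydroxyisoflavone F4. Teuber oxidation of its resorcinol-type ring B with K2[ON(SO3)2] gives isoflavone quinone F5, the 5-hydroxy analogue of 15, which closes the furan and tautomerises as in step 10 to give 17.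

Step 9 is the second risk: the hydroxyquinone is sensitive and 12 can over-oxidise. The fallback sets out from 11 and comes back at 13. Arylboronic acid F2, made from 11 as above, is oxidised with H2O2/NaOH (THF/H2O, 0 °C) to phenol F6. PhI(OAc)2 in MeCN/H2O at 0 °C oxidises this para-alkoxyphenol to MOM-protected hydroxyquinone F7 with loss of the para MOM group. Dilute HCl in THF/H2O at 20 °C hydrolyses the remaining vinylogous-ester MOM group to give 13, avoiding both free 2-prenylresorcinol and the nitroxide oxidant.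

Step 4 is the third risk: yields of such annulations are moderate, and closure onto the chelated 6-oxygen would give the 8-acetyl isomer. The fallback sets out from 4 and comes back at 6. The non-chelated 4-OH is alkylated with 3-chloro-3-methylbut-1-yne (K2CO3, KI, CuI cat., acetone, 55 °C) to give aryl propargyl ether F8. Heating in xylene at 140 °C triggers aromatic Claisen rearrangement to C5, 1,5-hydrogen shift and oxa-6π closure, which puts the pyran oxygen on the former 4-O by construction and gives 6.

**Further compounds**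
F1 | step 10 | 3-iodo-5-(methoxymethoxy)-6,8,8-trimethyl-4H,8H-pyrano[2,3-f]chromen-4-one | O=c1c(I)coc2c1c(OCOC)c(C)c1OC(C)(C)C=Cc12
F2 | step 10 | [2,4-bis(methoxymethoxy)-3-(3-methylbut-2-en-1-yl)phenyl]boronic acid | COCOc1ccc(B(O)O)c(OCOC)c1CC=C(C)C
F3 | step 10 | 3-[2,4-bis(methoxymethoxy)-3-(3-methylbut-2-en-1-yl)phenyl]-5-(methoxymethoxy)-6,8,8-trimethyl-4H,8H-pyrano[2,3-f]chromen-4-one | COCOc1ccc(-c2coc3c(c2=O)c(OCOC)c(C)c2OC(C)(C)C=Cc32)c(OCOC)c1CC=C(C)C
F4 | step 10 | 3-[2,4-dihydroxy-3-(3-methylbut-2-en-1-yl)phenyl]-5-hydroxy-6,8,8-trimethyl-4H,8H-pyrano[2,3-f]chromen-4-one | CC(C)=CCc1c(O)ccc(c1O)-c1coc2c(c1=O)c(O)c(C)c1OC(C)(C)C=Cc21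
F5 | step 10 | 2-hydroxy-5-(5-hydroxy-6,8,8-trimethyl-4-oxo-4H,8H-pyrano[2,3-f]chromen-3-yl)-3-(3-methylbut-2-en-1-yl)cyclohexa-2,5-diene-1,4-dione | CC(C)=CCC1=C(O)C(=O)C=C(C1=O)c1coc2c(c1=O)c(O)c(C)c1OC(C)(C)C=Cc21
F6 | step 9 | 2,4-bis(methoxymethoxy)-3-(3-methylbut-2-en-1-yl)phenol | COCOc1ccc(O)c(OCOC)c1CC=C(C)C
F7 | step 9 | 2-(methoxymethoxy)-3-(3-methylbut-2-en-1-yl)cyclohexa-2,5-diene-1,4-dione | COCOC1=C(CC=C(C)C)C(=O)C=CC1=O
F8 | step 4 | 1-{6-hydroxy-2-(methoxymethoxy)-3-methyl-4-[(2-methylbut-3-yn-2-yl)oxy]phenyl}ethan-1-one | CC(=O)c1c(OCOC)c(C)c(OC(C)(C)C#C)cc1O
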